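**Plan**

- Retrosynthesis: the saturated C1–C2 bond of cyclohexanone ring A is traced back to an enone. Then the aryl ether C–O bond of dihydrofuran ring B and the bond from the quaternary carbon of ring A to benzene ring C are cut together, which opens the 20-membered ring. Last, the two amide C–N bonds are cut to give spermidine and two p-coumaric acids.
- Enabling feature: the quaternary carbon of ring A lies para to the ring-A carbonyl, carries an acrylamide arm and is bonded to the ring-C carbon ortho to the ring-B oxygen; ring C carries its own acrylamide arm para to that oxygen. Ring A is therefore a dearomatised p-coumaroyl unit and ring C an intact one, both held by the primary nitrogens of one spermidine.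
- Forward: the open chain is joined first (active ester, then double N-acylation). One oxidative para–ortho phenol coupling then closes the macrocycle and an oxa-Michael addition closes ring B. Conjugate reduction of the remaining ring-A enone finishes the route.
- Stereochemistry: both alkenes are E from p-coumaric acid. The quaternary carbon (S) and the oxygen-bearing ring-fusion carbon (R) arise together when the phenol adds to one of two enantiotopic enone arms inside the oxidase; the cis fusion is forced by the 5/6 ring system.

Key step: step 3

Assumption: a phenol-coupling cytochrome P450 that accepts the bis-amide can be obtained, from seed microsomes of the lunarine-producing plant Lunaria annua or by screening recombinant plant P450s of the CYP719B and CYP80 families. Locants 4a (oxygen-bearing ring-fusion carbon) and 9b (quaternary carbon) are those of the dibenzofuran core.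

Step 1
Reactants: 1 (E)-p-coumaric acid; 2 N-hydroxysuccinimide
Product: 3 N-succinimidyl (E)-p-coumarate (2,5-dioxopyrrolidin-1-yl (E)-3-(4-hydroxyphenyl)prop-2-enoate; phenol free)
Conditions: DCC (1.05 equiv), THF, 0 °C to rt; filter
Reagents that add atoms: none
Why: Carbodiimide-mediated active-ester formation, in which DCC turns the acid into an O-acylisourea that the acidic N–OH group of 2 captures much faster than the weakly nucleophilic phenol, so the ester should form without phenol protection and with the E alkene untouched.

Step 2
Reactants: 4 spermidine (N-(3-aminopropyl)butane-1,4-diamine); 3 N-succinimidyl (E)-p-coumarate (2.0 equiv)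
Product: 5 N1,N8-bis[(E)-p-coumaroyl]spermidine (both primary nitrogens acylated, central NH free)
Conditions: 3 added dropwise to 4, THF/DMF, −20 to 0 °C
Reagents that add atoms: none
Why: Chemoselective aminolysis of an N-hydroxysuccinimide ester, in which the two unhindered primary amines of 4 react much faster at low temperature than the secondary amine or the phenols, so exactly two equivalents of 3 should leave the central nitrogen free.

Step 3
Reactants: 5 N1,N8-bis[(E)-p-coumaroyl]spermidine
Product: 7 (4aR,9bS)-macrocyclic cyclohexenone (target skeleton that still has the C1=C2 double bond in ring A), via macrocyclic dienone phenol 6 (not isolated)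
Conditions: phenol-coupling cytochrome P450 with NADPH–P450 reductase (microsomes), NADP+ (cat.), D-glucose, glucose dehydrogenase, air, phosphate buffer pH 7.5, 2% DMSO, 30 °C
Reagents that add atoms: none
Why: Proposed new method: the oxo-iron haem of the P450 takes the two phenolic hydrogen atoms one after the other without transferring oxygen, and the two phenoxyl radicals, held in the pocket, pair between the ring carbon para to oxygen of the coumaroyl unit on the four-carbon arm and a ring carbon ortho to oxygen of the other unit; enolisation re-aromatises ring C and leaves the 4-aryl-4-alkenylcyclohexa-2,5-dienone 6. The closest known reaction types are the intramolecular para–ortho phenol coupling of salutaridine synthase (CYP719B1) and the P450 biaryl macrocyclisations of tethered phenols in peptide biosynthesis, but no such coupling has been run on a bis(cinnamoyl)polyamine in a flask. The 20-membered ring closes by radical–radical C–C combination across the spermidine tether, and ring B closes by 5-exo-trig oxa-Michael addition of the regenerated phenol to one enone arm. Both stereocentres are created in that addition: the quaternary carbon becomes stereogenic only when one of its two enantiotopic enone arms is attacked, so the choice of arm (9b S, 4a R) has to be made by the chiral pocket before 6 is released, whereas the cis fusion is imposed by the 5/6 ring system. The step needs para–ortho C–C pairing instead of the couplings through the side-chain β-carbon (8–8, 8–5, 8–O–4) that free p-coumaroyl radicals prefer, and dearomatisation of the unit on the four-carbon arm; the substrate offers two equally electron-rich 4-substituted phenols and a protonated secondary amine as an anchor that orients the unsymmetrical chain, and the enzyme has to supply the rest, so selectivity is the open point. Product 7 is kept at or below room temperature and near neutral pH, because base could reopen ring B to achiral 6.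

Step 4
Reactants: 7 (4aR,9bS)-macrocyclic cyclohexenone
Product: 8 target, (4aR,9bS)-macrocyclic cyclohexanone
Conditions: [(Ph3P)CuH]6 (0.4 equiv of hexamer), degassed THF/benzene, H2O (5 equiv), rt; aq. NH4Cl work-up
Reagents that add atoms: none
Why: Copper hydride conjugate reduction with Stryker's reagent, in which hydride adds 1,4 to the cis-enone of ring A much faster than to the two unsaturated secondary amides (poorer acceptors, one conjugated to ring C, the other shielded by the quaternary carbon), the copper enolate lies on the side away from the aryloxy group and is protonated by water, no stereocentre is formed, and once the second enone arm is saturated ring B can no longer open to a symmetric dienone, so the configuration is locked.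

**Compound list**

1 | (E)-p-coumaric acid, (E)-3-(4-hydroxyphenyl)prop-2-enoic acid | OC(=O)/C=C/c1ccc(O)cc1 | starting material
2 | N-hydroxysuccinimide | ON1C(=O)CCC1=O | starting material
3 | N-succinimidyl (E)-p-coumarate, 2,5-dioxopyrrolidin-1-yl (E)-3-(4-hydroxyphenyl)prop-2-enoate | O=C(/C=C/c1ccc(O)cc1)ON1C(=O)CCC1=O | intermediate
4 | spermidine, N-(3-aminopropyl)butane-1,4-diamine | NCCCCNCCCN | starting material
5 | N1,N8-bis[(E)-p-coumaroyl]spermidine | Oc1ccc(/C=C/C(=O)NCCCCNCCCNC(=O)/C=C/c2ccc(O)cc2)cc1 | intermediate
6 | achiral 20-membered macrocyclic cyclohexa-2,5-dienone; C4 of the dienone carries the (E)-acrylamide arm of the butylene side and is bonded to the ring-C carbon ortho to the free phenol OH | O=C1C=CC2(C=C1)/C=C/C(=O)NCCCCNCCCNC(=O)/C=C/c1ccc(O)c2c1 | intermediate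
7 | (4aR,9bS)-cis-4,4a-dihydrodibenzo[b,d]furan-3(9bH)-one whose C9b and C8 are bridged by (E)-CH=CH–C(=O)NH(CH2)4NH(CH2)3NHC(=O)–CH=CH-(E), butylene end on the C9b side | O=C1C=C[C@]23/C=C/C(=O)NCCCCNCCCNC(=O)/C=C/c4ccc(c2c4)O[C@@H]3C1 | intermediate
8 | CNP0415009.1, the (4aR,9bS)-1,2,4,4a-tetrahydro analogue of 7 (saturated cyclohexanone ring A, both acrylamides E) | O=C1CC[C@]23/C=C/C(=O)NCCCCNCCCNC(=O)/C=C/c4ccc(c2c4)O[C@@H]3C1 | target

**Totals**

Total step count: 4. Longest linear sequence: 4 steps (1 → 3 → 5 → 7 → 8).

**Steps most likely to fail**

1. Step 3 (proposed method). The oxidase may not turn the substrate over on a preparative scale. The radicals may pair through the side-chain β-carbons, or the wrong ring may be dearomatised. The dienone may also leave the pocket before ring B closes, so that the enone arm is chosen without facial control.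

   Fallback in known chemistry, setting out from spermidine 4 and returning at 7: the tricyclic core is made by a dearomatising Diels–Alder reaction and the 20-membered ring by olefination. Formalin should convert 4 into the hexahydropyrimidine aminal 4-(1,3-diazinan-1-yl)butan-1-amine F1, which masks the secondary nitrogen and tells the two ends apart. Its primary amine is acylated with diethylphosphonoacetic acid (EDC·HCl, HOBt, CH2Cl2) to the phosphonoacetamide F2, and the ring N–H with acryloyl chloride (iPr2NEt, −20 °C) to the acrylamide linker F3.

   In parallel, purchased 5-bromo-1-benzofuran-3-carbaldehyde and Danishefsky's diene (ZnCl2, toluene, or 12–16 kbar) should add across the furan C2=C3 bond. The CH2 terminus of the diene bonds to C2, so the formyl-bearing C3 becomes the quaternary carbon, giving the cis-fused silyl enol ether cycloadduct F4. TFA in CH2Cl2 then expels methanol and the silyl group to give the racemic tricyclic enone aldehyde F5, which already holds rings A, B and C. A Heck reaction of the aryl bromide of F5 with F3 (Pd(OAc)2, P(o-tol)3, Et3N, MeCN, 80 °C) should give the cinnamamide aldehyde F6. An intramolecular Horner–Wadsworth–Emmons reaction under Masamune–Roush conditions (LiCl, iPr2NEt, MeCN, high dilution) closes the macrocycle to the methylene-bridged macrocycle F7. Malonic acid in pyridine/EtOH removes the N–CH2–N bridge (Knoevenagel capture of formaldehyde) to give racemic 7.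

   F4 to F7 are racemic and are drawn as the enantiomer that leads to 7. Chromatography on a chiral stationary phase separates 7 from its mirror image ent-7 F8. F8 can be returned to the racemate by warming with Et3N, since ring B should open reversibly to the achiral dienone 6. The same resolution would also serve if the enzymatic step gave 7 in low enantiomeric purity.

2. Step 4. Hydride may also add to an unsaturated amide, the ketone may be over-reduced, or the reaction may stall because the secondary amine binds copper.

   Fallback, setting out from 7 and returning at 8: direct 1,4-hydride delivery is replaced by 1,2-reduction followed by an internal hydrogen shift. Luche reduction (NaBH4, CeCl3·7H2O, MeOH, −40 °C) touches only the ketone and should give the allylic alcohol F9 (either C3 epimer serves). Redox isomerisation with (η5-C5Ph5)Ru(CO)2Cl and t-BuOK (cat.) in toluene/THF at rt then moves the carbinol hydrogen to the neighbouring alkene carbon through a ruthenium alkoxide and hydride, which the acrylamides cannot enter, and should give 8.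

3. Step 2. Acylation may run on to the secondary nitrogen or stop after one acyl group, giving mixtures that are hard to separate.

   Fallback, setting out from 4 and returning at 5: the central nitrogen is blocked before acylation. Ethyl trifluoroacetate (2 equiv, MeOH, 0 °C) caps only the primary amines to give N1,N8-bis(trifluoroacetyl)spermidine F10. Boc2O then protects the secondary nitrogen to give the N4-Boc bis(trifluoroacetamide) F11. K2CO3 in aqueous MeOH removes the trifluoroacetyl groups to give N4-Boc-spermidine F12. Acylation with 3 (2 equiv, THF/DMF, 0 °C) gives the N4-Boc bis-amide F13. TFA/CH2Cl2 with triisopropylsilane as cation scavenger should return 5.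

**Further compounds**

F1 | step 3 | 4-(1,3-diazinan-1-yl)butan-1-amine (N1,N4-methylene aminal of spermidine) | NCCCCN1CCCNC1
F2 | step 3 | diethyl [2-({4-(1,3-diazinan-1-yl)butyl}amino)-2-oxoethyl]phosphonate | CCOP(=O)(OCC)CC(=O)NCCCCN1CCCNC1
F3 | step 3 | diethyl [2-({4-[3-(prop-2-enoyl)-1,3-diazinan-1-yl]butyl}amino)-2-oxoethyl]phosphonate | CCOP(=O)(OCC)CC(=O)NCCCCN1CCCN(C1)C(=O)C=C
F4 | step 3 | racemic cis-fused cycloadduct, 8-bromo-1-methoxy-3-(trimethylsilyloxy)-1,4,4a,9b-tetrahydrodibenzo[b,d]furan-9b-carbaldehyde (methoxy epimers; ring fusion as in F5) | C[Si](C)(C)OC1=CC(OC)[C@]2(C=O)c3cc(Br)ccc3O[C@@H]2C1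
F5 | step 3 | racemic (4aR*,9bS*)-8-bromo-3-oxo-4,4a-dihydrodibenzo[b,d]furan-9b(3H)-carbaldehyde | O=C1C=C[C@]2(C=O)c3cc(Br)ccc3O[C@@H]2C1
F6 | step 3 | racemic Heck product, F5 with the bromine replaced by the (E)-CH=CH–C(=O) group on the ring nitrogen of F3 (phosphonoacetamide and aldehyde retained) | O=C1C=C[C@]2(C=O)c3cc(/C=C/C(=O)N4CCCN(CCCCNC(=O)CP(=O)(OCC)OCC)C4)ccc3O[C@@H]2C1
F7 | step 3 | racemic methylene-bridged macrocycle, 7 with a CH2 joining the ring-C-side amide nitrogen to the central nitrogen | O=C1C=C[C@]23/C=C/C(=O)NCCCCN5CCCN(C5)C(=O)/C=C/c4ccc(c2c4)O[C@@H]3C1
F8 | step 3 | ent-7, the (4aS,9bR) mirror image of 7 | O=C1C=C[C@@]23/C=C/C(=O)NCCCCNCCCNC(=O)/C=C/c4ccc(c2c4)O[C@H]3C1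
F9 | step 4 | allylic alcohol of 7 (C3 carbinol, either epimer; 4a and 9b as in 7) | OC1C=C[C@]23/C=C/C(=O)NCCCCNCCCNC(=O)/C=C/c4ccc(c2c4)O[C@@H]3C1
F10 | step 2 | N1,N8-bis(trifluoroacetyl)spermidine | O=C(NCCCCNCCCNC(=O)C(F)(F)F)C(F)(F)F
F11 | step 2 | tert-butyl N-[4-(trifluoroacetamido)butyl]-N-[3-(trifluoroacetamido)propyl]carbamate | CC(C)(C)OC(=O)N(CCCCNC(=O)C(F)(F)F)CCCNC(=O)C(F)(F)F
F12 | step 2 | N4-Boc-spermidine, tert-butyl N-(4-aminobutyl)-N-(3-aminopropyl)carbamate | CC(C)(C)OC(=O)N(CCCCN)CCCN
F13 | step 2 | N4-Boc-N1,N8-bis[(E)-p-coumaroyl]spermidine | CC(C)(C)OC(=O)N(CCCCNC(=O)/C=C/c1ccc(O)cc1)CCCNC(=O)/C=C/c1ccc(O)cc1
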